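Assumption: threo and erythro are used in the Fischer sense for the acyclic 1-aryl-2-aryloxypropan-1-ols, so the threo alcohol is (1R,2R). The bicyclic core is numbered O1, C2 (aryl), C3 (methyl), O4, C4a, C5 (OMe), C6, C7 (side chain), C8, C8a; the benzo ring is ring A and the trimethoxyphenyl ring is ring C.

## The problem

Target 15 is a trans-2-aryl-3-methyl-2,3-dihydro-1,4-benzodioxine in which ring A carries a methoxy group at C5 and an (E)-3-hydroxyprop-1-enyl chain at C7, and C2 carries a 3,4,5-trimethoxyphenyl group (ring C). The two dioxane oxygens are not interchangeable: O4, bound to the methyl-bearing C3, is para to the C7 chain, whereas O1, bound to the benzylic C2, is meta to it, so each oxygen has to be delivered to its own arene carbon. The two adjacent stereocentres, C2 (R) and C3 (R), are trans; C3 is an ordinary secondary ether carbon that can be taken from the chiral pool and can then steer C2 by 1,2-induction, while the reverse order is unattractive because C2 is a benzylic C–O centre on an electron-rich ring. That same centre ionises under strong acid, and any α-aryloxy ketone used on the way can enolise at the future C3, so acid after ring closure and base at the ketone stage both have to be avoided. The cinnamyl alcohol is the most fragile part (a styrene, oxidisable and acid-labile) and is best completed last from a robust one-carbon handle at C7. The enabling feature is in ring A: C4a–O4 is flanked by C8a–O1 and C5–OMe, so ring A is a 2,6-dioxygenated 4-substituted phenyl ether, a syringyl unit with one ortho oxygen tied back to the side chain. If O1 starts as a second methoxy group, ring A of the precursor has a mirror plane through C4a and C7, and replacing either methoxy by the C2 hydroxyl gives the correct regiochemistry by symmetry.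

## Retrosynthesis

**Side chain (15 ⇒ 14 ⇒ 12 ⇒ 11).** The allylic C–O of 15 is traced to the ester of cinnamate 14, and the Cα=Cβ bond of 14 is cut in a Wittig sense to aldehyde 13. Aldehyde 13 is generated in the flask from benzylic alcohol 12, which comes from silyl ether 11. Carrying a styrene or cinnamate through the ring closure was rejected: a conjugated alkene on an electron-rich ring would be the first site of one-electron oxidation and is photo-isomerisable. An aldehyde or ester on ring A would make ring A the poorer electron donor of the two arenes. A silyloxymethyl group behaves electronically as an alkyl group, survives organomagnesium and hydride reagents, and is removed by fluoride. The forward reactions asked for are routine.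

**Dioxane ring (11 ⇒ 10).** The O1–C8a bond is cut and C8a receives a methoxy group, giving the acyclic threo ether alcohol 10 with a mirror-symmetric syringyl ring A. The neighbouring cuts are less attractive. Cutting O1–C2 means a substitution at the benzylic stereocentre and needs a differentiated catechol. Cutting O4–C3 means an SN2 reaction at a hindered secondary carbon next to a benzylic centre. The chosen cut breaks no bond at either stereocentre and removes the regiochemical question altogether. Precursor 10 has one ring fewer and its ring A comes directly from syringaldehyde 1. The forward reaction must replace an unactivated aryl methoxy group on an electron-rich ring by a secondary hydroxyl; classical SNAr cannot do this, so the ring is activated as its radical cation.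

**C1 stereocentre (10 ⇒ 9).** The C1–H bond is cut to ketone 9. Setting C1 by hydride delivery under 1,2-induction from C2 is preferred over aryl addition to an α-aryloxy aldehyde, which is more prone to racemise and less predictable in facial selectivity. The forward step must give the threo isomer and must not enolise the ketone.

**Aryl ketone (9 ⇒ 6 + 8).** The C1–aryl bond is cut to Weinreb amide 6 and aryl Grignard reagent 8, made from bromide 7. This separates ring C as a commercial bromoarene and leaves a three-carbon acyl unit that already holds the C2 stereocentre. The forward step needs mono-addition and a quench that spares that stereocentre.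

**Functional-group adjustments (6 ⇒ 5 ⇒ 4 ⇒ 3).** The amide is traced to ethyl ester 5, the silyl ether to alcohol 4, and the alcohol to aldehyde 3. The formyl group of 3 is wanted in the first step because it makes the phenol acidic, but it must be masked before organometallic chemistry. Reduction and silylation turn it into the group that the key step needs.

**Aryl ether (3 ⇒ 1 + 2).** The O–C2 bond (the future O4–C3) is cut to syringaldehyde 1 and ethyl (S)-lactate 2. A Mitsunobu reaction forms this bond with inversion, so the inexpensive (S)-lactate supplies the (R) centre. The alternative of displacing a leaving group on a propiophenone would give a racemate.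

## Roads not taken

**Alternative 1:** Both aryl–oxygen bonds of the dioxane (O4–C4a and O1–C8a) are cut and ring A is reduced to a cyclohexane-1,3-dione, to be aromatised afterwards.

- Forward key step: Rh2(OAc)4 would decompose the diazo dione A2 (methyl 4-diazo-3,5-dioxocyclohexane-1-carboxylate). The carbenoid would insert into the free C2 hydroxyl of A3, the benzylic mono-silyl ether of diol A4. Acid would then remove the silyl group and condense the benzylic hydroxyl onto one of the two equivalent ketones to give the bicyclic enone ester A1.
- Merits: the order of events dictates which oxygen goes to which ring carbon, the dione is symmetric, and both stereocentres could come from one catalytic asymmetric dihydroxylation. O–H insertion of 2-diazo-1,3-diones and acid-catalysed enol ether formation are known reaction types, so the centre of this road is more secure than that of the chosen plan.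
- Weak points: A3 requires silylation of one of two secondary hydroxyls of A4. The acid condensation exposes an electron-rich benzylic C–O bond to ionising conditions and puts C2 at risk. After A1 the arene must still be made: dehydrogenation to a phenol, O-methylation, then reduction, oxidation, olefination and reduction at the C7 ester.
- Comparison: the oxygenation pattern that the chosen route buys with syringaldehyde 1 has to be manufactured here, and the total would be clearly longer. The chosen plan sets against the better precedent of Alternative 1 a shorter sequence, routine steps on both sides of the key step, and a known-chemistry fallback for the same bond.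

**Alternative 2:** Ring A is opened at C5–C6 and built last from an open-chain keto ester.

- Forward key step: the methyl ketone enolate of the dioxene keto ester A6 would attack the ester carbonyl in a Claisen-type closure, and enolisation would give the resorcinol A5.
- Merits: the C5 and C7 oxygens arise automatically. The C7 oxygen could serve as a sulfonate handle, so the whole three-carbon chain might be attached in one cross-coupling. That endgame would be shorter than steps 8–10 of the chosen plan, and in this respect the alternative is better.
- Weak points: A6 is a tetrasubstituted dioxene whose two alkene carbons carry different chains and must each be bound to the right oxygen, so the regiochemical problem is moved, not solved. The methylene between the ketone and the dioxene is more acidic than the terminal methyl, so the wrong enolate is favoured. The two phenols of A5 must then be told apart, one methylated and the other replaced by carbon.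
- Comparison: the chosen plan starts from a ring A with every substituent in place and needs no phenol differentiation. Its only disadvantage is a three-step chain extension.

**Alternative 3:** The O1–C2 bond is cut and C2 is left as a benzylic methylene.

- Forward key step: 2,3-dichloro-5,6-dicyano-1,4-benzoquinone (DDQ) would abstract hydride from the benzylic CH2 of phenol A8, and the ortho hydroxyl would trap the cation to give aldehyde A7, which is identical with 13.
- Merits: this is the shortest road. A8 needs no benzylic oxygen and no diastereoselective reduction, A7 is already at the aldehyde stage, and oxidative C–H etherification with DDQ is a known reaction type. The whole synthesis might take five or six steps, so in step economy and precedent this alternative is better than the chosen plan.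
- Weak points:
  - C2 is created in the key step through a planar benzylic cation, with only the C3 methyl to bias the face.
  - The C2–H bond of A7 is benzylic and α-oxygenated, so it is a better hydride donor than the CH2 of A8. Over-oxidation and loss of configuration are built into the step.
  - The 3,4,5-trimethoxyphenyl group is a mediocre hydride-donor arene because its central methoxy group is twisted out of conjugation.
  - A free phenol is itself a substrate for DDQ.
  - A8 requires etherification of only one of the two adjacent hydroxyls of the catechol aldehyde A9.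
- Comparison: the chosen plan is longer and its key step is less precedented. It sets against this that both stereocentres are fixed before ring closure by reactions of predictable sense, the closure touches neither of them, and regiochemistry follows from symmetry instead of from selective alkylation.

Key step: step 7

## Route

Step 1
Reactants: 1 syringaldehyde (4-hydroxy-3,5-dimethoxybenzaldehyde); 2 ethyl (S)-lactate
Product: 3 ethyl (2R)-2-(4-formyl-2,6-dimethoxyphenoxy)propanoate
Conditions: PPh3, DIAD, THF, 0 °C to rt
Reagents that add atoms: none
Why: Mitsunobu etherification; the para-formyl group makes the phenol acidic enough, and SN2 displacement at the activated lactate carbinol inverts (S) to (R), the configuration needed at the future C3.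

Step 2
Reactants: 3 ethyl (2R)-2-(4-formyl-2,6-dimethoxyphenoxy)propanoate
Product: 4 ethyl (2R)-2-[4-(hydroxymethyl)-2,6-dimethoxyphenoxy]propanoate
Conditions: NaBH4, EtOH, 0 °C
Reagents that add atoms: none
Why: Chemoselective borohydride reduction of an aryl aldehyde in the presence of an ester; short reaction at 0 °C in ethanol leaves the ethyl ester and its α-stereocentre untouched.

Step 3
Reactants: 4 ethyl (2R)-2-[4-(hydroxymethyl)-2,6-dimethoxyphenoxy]propanoate
Product: 5 ethyl (2R)-2-[4-({[tert-butyl(dimethyl)silyl]oxy}methyl)-2,6-dimethoxyphenoxy]propanoate
Conditions: t-BuMe2SiCl, imidazole, DMF, rt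
Reagents that add atoms: tert-butyl(chloro)dimethylsilane, CC(C)(C)[Si](C)(C)Cl
Why: Standard imidazole-promoted silylation of a primary benzylic alcohol; the silyl ether masks the hydroxyl for steps 4–7.

Step 4
Reactants: 5 ethyl (2R)-2-[4-({[tert-butyl(dimethyl)silyl]oxy}methyl)-2,6-dimethoxyphenoxy]propanoate
Product: 6 (2R)-2-[4-({[tert-butyl(dimethyl)silyl]oxy}methyl)-2,6-dimethoxyphenoxy]-N-methoxy-N-methylpropanamide
Conditions: MeNH(OMe)·HCl, i-PrMgCl, THF, −20 to 0 °C
Reagents that add atoms: N,O-dimethylhydroxylamine hydrochloride, CNOC.Cl
Why: Direct ester-to-Weinreb-amide conversion by the chloromagnesium amide formed in the flask; this weakly basic nucleophile at low temperature should acylate without epimerising the α-aryloxy centre.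

Step 5
Reactants: 6 (2R)-2-[4-({[tert-butyl(dimethyl)silyl]oxy}methyl)-2,6-dimethoxyphenoxy]-N-methoxy-N-methylpropanamide; 7 5-bromo-1,2,3-trimethoxybenzene
Product: 9 (2R)-2-[4-({[tert-butyl(dimethyl)silyl]oxy}methyl)-2,6-dimethoxyphenoxy]-1-(3,4,5-trimethoxyphenyl)propan-1-one, via (3,4,5-trimethoxyphenyl)magnesium bromide 8 (not isolated)
Conditions: 7, Mg, THF, rt to 40 °C; then 6, THF, 0 °C; sat. aq. NH4Cl, 0 °C
Reagents that add atoms: magnesium, [Mg] (taken up into 8 only)
Why: Grignard formation followed by acylation with a Weinreb amide; the N-methoxy chelate holds the tetrahedral adduct until the cold, near-neutral quench, so over-addition is avoided and the enolisable ketone is released only at the end.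

Step 6
Reactants: 9 (2R)-2-[4-({[tert-butyl(dimethyl)silyl]oxy}methyl)-2,6-dimethoxyphenoxy]-1-(3,4,5-trimethoxyphenyl)propan-1-one
Product: 10 (1R,2R)-2-[4-({[tert-butyl(dimethyl)silyl]oxy}methyl)-2,6-dimethoxyphenoxy]-1-(3,4,5-trimethoxyphenyl)propan-1-ol
Conditions: LiBH(s-Bu)3, THF, −78 °C; then aq. NH4Cl
Reagents that add atoms: none
Why: Felkin–Anh (polar) 1,2-induction: the bulky hydride attacks anti to the aryloxy group and past the hydrogen of C2, which sets C1 as R and gives the threo alcohol; the hindered, poorly coordinating aryl ether oxygen disfavours the chelate that would lead to the erythro isomer.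

Step 7
Reactants: 10 (1R,2R)-2-[4-({[tert-butyl(dimethyl)silyl]oxy}methyl)-2,6-dimethoxyphenoxy]-1-(3,4,5-trimethoxyphenyl)propan-1-ol
Product: 11 tert-butyl{[(2R,3R)-5-methoxy-3-methyl-2-(3,4,5-trimethoxyphenyl)-2,3-dihydro-1,4-benzodioxin-7-yl]methoxy}dimethylsilane
Conditions: 9-mesityl-3,6-di-tert-butyl-10-phenylacridinium tetrafluoroborate (5 mol %), 455 nm LEDs, ClCH2CH2Cl/CF3CH2OH 4:1, 0.02 M, N2, rt
Reagents that add atoms: none
Why: Proposed new method: the photoexcited acridinium should oxidise the syringyl ring of 10 to its radical cation, the C1 hydroxyl adds to a methoxy-bearing carbon, proton loss gives a cyclohexadienyl radical, and the acridine radical reduces it so that methoxide departs and the arene is restored, a redox-neutral cycle with methanol as the only by-product; the closest known reaction type is the acridinium-photocatalysed cation-radical-accelerated nucleophilic aromatic substitution of methoxyarenes by nitrogen nucleophiles, extended here to a tethered secondary alcohol. The dioxane ring closes by O–C(aryl) bond formation in a six-membered ortho-fused mode (6-exo with respect to the C8–C8a π bond), helped by the out-of-plane twist of the doubly ortho-substituted aryl ether, which holds the side chain over the ring face. No stereocentre is formed and no bond to C1 or C2 is broken, so the threo configuration from step 6 should appear unchanged as (2R,3R). Within ring A no regiochemical choice exists, because the two methoxy groups are mirror images of each other and the only C–H positions would need a seven-membered closure. The step needs ortho attack to beat spiro attack at the tether-bearing carbon (which would open a Smiles-type aryl shift and a regioisomeric dioxane); the singly occupied orbital of a 1,2,3-trialkoxyarene with a twisted central alkoxy group is carried by the two outer oxygenated carbons and has a node at the central one, and only the six-membered adduct can lose methanol irreversibly. It also needs cyclisation to beat Cα–Cβ scission and benzylic oxidation from the ring-C radical cation; the same nodal pattern puts the ring-C carbon that bears the carbinol at a node, and these net oxidations cannot turn the catalyst over when no terminal oxidant or base is present. Ring C is oxidised reversibly but has no nucleophile within reach, so hole exchange returns the charge to ring A, and high dilution with a radical-cation-stabilising fluoroalcohol co-solvent favours the intramolecular path.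

Step 8
Reactants: 11 tert-butyl{[(2R,3R)-5-methoxy-3-methyl-2-(3,4,5-trimethoxyphenyl)-2,3-dihydro-1,4-benzodioxin-7-yl]methoxy}dimethylsilane
Product: 12 [(2R,3R)-5-methoxy-3-methyl-2-(3,4,5-trimethoxyphenyl)-2,3-dihydro-1,4-benzodioxin-7-yl]methanol
Conditions: Bu4NF, THF, 0 °C to rt
Reagents that add atoms: none
Why: Fluoride-mediated cleavage of a primary silyl ether; the conditions are non-acidic, so the benzylic ether stereocentre C2 is not at risk.

Step 9
Reactants: 12 [(2R,3R)-5-methoxy-3-methyl-2-(3,4,5-trimethoxyphenyl)-2,3-dihydro-1,4-benzodioxin-7-yl]methanol
Product: 14 ethyl (2E)-3-[(2R,3R)-5-methoxy-3-methyl-2-(3,4,5-trimethoxyphenyl)-2,3-dihydro-1,4-benzodioxin-7-yl]prop-2-enoate, via benzodioxine-7-carbaldehyde 13 (not isolated)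
Conditions: MnO2, Ph3P=CHCO2Et, CH2Cl2, rt
Reagents that add atoms: ethyl (triphenyl-λ5-phosphanylidene)acetate, CCOC(=O)C=P(c1ccccc1)(c1ccccc1)c1ccccc1
Why: Tandem MnO2 oxidation–Wittig olefination: the electron-rich benzylic alcohol is oxidised selectively and the aldehyde is trapped as it forms by the stabilised ylide, which gives the (E)-cinnamate under thermodynamic control.

Step 10
Reactants: 14 ethyl (2E)-3-[(2R,3R)-5-methoxy-3-methyl-2-(3,4,5-trimethoxyphenyl)-2,3-dihydro-1,4-benzodioxin-7-yl]prop-2-enoate
Product: 15 (2E)-3-[(2R,3R)-5-methoxy-3-methyl-2-(3,4,5-trimethoxyphenyl)-2,3-dihydro-1,4-benzodioxin-7-yl]prop-2-en-1-ol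
Conditions: i-Bu2AlH, CH2Cl2, −78 °C; aq. potassium sodium tartrate
Reagents that add atoms: none
Why: 1,2-Reduction of an α,β-unsaturated ester by i-Bu2AlH gives the allylic alcohol with retention of the E geometry; aryl methyl ethers and the dioxane are inert at −78 °C.

## Compound list

1 | syringaldehyde (4-hydroxy-3,5-dimethoxybenzaldehyde) | COc1cc(C=O)cc(OC)c1O | starting material
2 | ethyl (S)-lactate | CCOC(=O)[C@H](C)O | starting material
3 | ethyl (2R)-2-(4-formyl-2,6-dimethoxyphenoxy)propanoate | CCOC(=O)[C@@H](C)Oc1c(OC)cc(C=O)cc1OC | intermediate
4 | ethyl (2R)-2-[4-(hydroxymethyl)-2,6-dimethoxyphenoxy]propanoate | CCOC(=O)[C@@H](C)Oc1c(OC)cc(CO)cc1OC | intermediate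
5 | ethyl (2R)-2-[4-({[tert-butyl(dimethyl)silyl]oxy}methyl)-2,6-dimethoxyphenoxy]propanoate | CCOC(=O)[C@@H](C)Oc1c(OC)cc(CO[Si](C)(C)C(C)(C)C)cc1OC | intermediate
6 | (2R)-2-[4-({[tert-butyl(dimethyl)silyl]oxy}methyl)-2,6-dimethoxyphenoxy]-N-methoxy-N-methylpropanamide | CON(C)C(=O)[C@@H](C)Oc1c(OC)cc(CO[Si](C)(C)C(C)(C)C)cc1OC | intermediate
7 | 5-bromo-1,2,3-trimethoxybenzene | COc1cc(Br)cc(OC)c1OC | starting material
8 | (3,4,5-trimethoxyphenyl)magnesium bromide | COc1cc([Mg]Br)cc(OC)c1OC | intermediate
9 | (2R)-2-[4-({[tert-butyl(dimethyl)silyl]oxy}methyl)-2,6-dimethoxyphenoxy]-1-(3,4,5-trimethoxyphenyl)propan-1-one | COc1cc(C(=O)[C@@H](C)Oc2c(OC)cc(CO[Si](C)(C)C(C)(C)C)cc2OC)cc(OC)c1OC | intermediate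
10 | (1R,2R)-2-[4-({[tert-butyl(dimethyl)silyl]oxy}methyl)-2,6-dimethoxyphenoxy]-1-(3,4,5-trimethoxyphenyl)propan-1-ol | COc1cc([C@@H](O)[C@@H](C)Oc2c(OC)cc(CO[Si](C)(C)C(C)(C)C)cc2OC)cc(OC)c1OC | intermediate
11 | tert-butyl{[(2R,3R)-5-methoxy-3-methyl-2-(3,4,5-trimethoxyphenyl)-2,3-dihydro-1,4-benzodioxin-7-yl]methoxy}dimethylsilane | COc1cc([C@H]2Oc3cc(CO[Si](C)(C)C(C)(C)C)cc(OC)c3O[C@@H]2C)cc(OC)c1OC | intermediate
12 | [(2R,3R)-5-methoxy-3-methyl-2-(3,4,5-trimethoxyphenyl)-2,3-dihydro-1,4-benzodioxin-7-yl]methanol | COc1cc([C@H]2Oc3cc(CO)cc(OC)c3O[C@@H]2C)cc(OC)c1OC | intermediate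
13 | (2R,3R)-5-methoxy-3-methyl-2-(3,4,5-trimethoxyphenyl)-2,3-dihydro-1,4-benzodioxine-7-carbaldehyde | COc1cc([C@H]2Oc3cc(C=O)cc(OC)c3O[C@@H]2C)cc(OC)c1OC | intermediate
14 | ethyl (2E)-3-[(2R,3R)-5-methoxy-3-methyl-2-(3,4,5-trimethoxyphenyl)-2,3-dihydro-1,4-benzodioxin-7-yl]prop-2-enoate | COc1cc([C@H]2Oc3cc(/C=C/C(=O)OCC)cc(OC)c3O[C@@H]2C)cc(OC)c1OC | intermediate
15 | (2E)-3-[(2R,3R)-5-methoxy-3-methyl-2-(3,4,5-trimethoxyphenyl)-2,3-dihydro-1,4-benzodioxin-7-yl]prop-2-en-1-ol | COc1cc([C@H]2Oc3cc(/C=C/CO)cc(OC)c3O[C@@H]2C)cc(OC)c1OC | target

## Step count and risk assessment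

Total step count: 10. Longest linear sequence: 10 steps (from 1 or 2 to 15). Bromide 7 enters in step 5 through Grignard reagent 8, which is made in the same flask and adds no separate step.

**Step 7 (key step, the one step proposed as a new method).**
- What may go wrong:
  - Spiro attack of the hydroxyl at the tether-bearing carbon C4a, followed by cleavage of the original aryl–oxygen bond, would shift the aryl group from one oxygen to the other. Closure of the shifted ether would then give the regioisomeric dioxane.
  - Localisation of the hole on ring C could lead to Cα–Cβ scission or benzylic C–H loss. These paths consume the oxidising equivalents of the photocatalyst without turnover and would stall conversion.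
  - The product, whose ring A is a better electron donor than that of 10, may act as a hole sink and slow the reaction as it accumulates.
- Fallback (known chemistry, same O1–C8a bond, bromide in place of methoxide as leaving group): the detour sets out from ethyl (S)-lactate 2. It is coupled under the step 1 conditions with commercial 5-bromovanillin (3-bromo-4-hydroxy-5-methoxybenzaldehyde, COc1cc(C=O)cc(Br)c1O) to give ethyl (2R)-2-(2-bromo-4-formyl-6-methoxyphenoxy)propanoate F1. The operations of steps 2–6 then lead through ethyl (2R)-2-[2-bromo-4-(hydroxymethyl)-6-methoxyphenoxy]propanoate F2, ethyl (2R)-2-[2-bromo-4-({[tert-butyl(dimethyl)silyl]oxy}methyl)-6-methoxyphenoxy]propanoate F3, (2R)-2-[2-bromo-4-({[tert-butyl(dimethyl)silyl]oxy}methyl)-6-methoxyphenoxy]-N-methoxy-N-methylpropanamide F4 and (2R)-2-[2-bromo-4-({[tert-butyl(dimethyl)silyl]oxy}methyl)-6-methoxyphenoxy]-1-(3,4,5-trimethoxyphenyl)propan-1-one F5 to (1R,2R)-2-[2-bromo-4-({[tert-butyl(dimethyl)silyl]oxy}methyl)-6-methoxyphenoxy]-1-(3,4,5-trimethoxyphenyl)propan-1-ol F6. Intramolecular Pd-catalysed C–O coupling of F6 (Pd(OAc)2, 2-(di-tert-butylphosphino)-1,1'-binaphthyl, Cs2CO3, toluene, 80 °C) is an established way to 1,4-benzodioxanes from 2-(2-bromophenoxy)alkanols. It would close the ring and return to the route at 11. The position of bromine then defines the regiochemistry, at the cost of giving up the symmetric ring A.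

**Step 6.**
- What may go wrong: poor facial selectivity if partial chelation of lithium by the aryl ether or methoxy oxygens competes with the Felkin–Anh pathway, giving erythro alcohol alongside threo; enolisation of the ketone by the basic hydride would erode the C2 configuration.
- Fallback: starting from 9, switch from substrate control to catalyst control by asymmetric transfer hydrogenation with RuCl[(S,S)-TsDPEN](p-cymene) in HCO2H/Et3N. On the usual aryl-versus-alkyl facial discrimination this should deliver the (1R) carbinol under mildly acidic conditions and return to the route at 10; no compound outside the list is formed (F0).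

**Step 5.**
- What may go wrong: loss of configurational integrity at C2 by enolisation of the α-aryloxy aryl ketone during quench or purification, or incomplete acylation if the electron-rich Grignard reagent forms sluggishly.
- Fallback: starting from 6, avoid the ketone altogether. Reduction with LiAlH4 (THF, −78 °C) gives (2R)-2-[4-({[tert-butyl(dimethyl)silyl]oxy}methyl)-2,6-dimethoxyphenoxy]propanal F7. It is used at once in a chelation-controlled addition of 8 (MgBr2·OEt2, CH2Cl2, −78 °C). The Cram-chelate mode of aryl addition to an α-alkoxy aldehyde gives the syn (threo) product, so this returns directly to 10 and bypasses 9 and step 6.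

**Step 1.**
- What may go wrong: slow coupling because the phenol is flanked by two methoxy groups, with competing alkylation of the reduced azodicarboxylate or elimination of the activated lactate.
- Fallback: starting from 2, make ethyl (2S)-2-{[(trifluoromethyl)sulfonyl]oxy}propanoate F8 with (CF3SO2)2O and 2,6-lutidine (CH2Cl2, −78 °C). Displace the triflate with the phenoxide of 1 (K2CO3, MeCN, 0 °C to rt); this SN2 reaction also proceeds with inversion and returns to the route at 3.

## Further compounds

F1 | step 7 | ethyl (2R)-2-(2-bromo-4-formyl-6-methoxyphenoxy)propanoate | CCOC(=O)[C@@H](C)Oc1c(Br)cc(C=O)cc1OC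
F2 | step 7 | ethyl (2R)-2-[2-bromo-4-(hydroxymethyl)-6-methoxyphenoxy]propanoate | CCOC(=O)[C@@H](C)Oc1c(Br)cc(CO)cc1OC
F3 | step 7 | ethyl (2R)-2-[2-bromo-4-({[tert-butyl(dimethyl)silyl]oxy}methyl)-6-methoxyphenoxy]propanoate | CCOC(=O)[C@@H](C)Oc1c(Br)cc(CO[Si](C)(C)C(C)(C)C)cc1OC
F4 | step 7 | (2R)-2-[2-bromo-4-({[tert-butyl(dimethyl)silyl]oxy}methyl)-6-methoxyphenoxy]-N-methoxy-N-methylpropanamide | CON(C)C(=O)[C@@H](C)Oc1c(Br)cc(CO[Si](C)(C)C(C)(C)C)cc1OC
F5 | step 7 | (2R)-2-[2-bromo-4-({[tert-butyl(dimethyl)silyl]oxy}methyl)-6-methoxyphenoxy]-1-(3,4,5-trimethoxyphenyl)propan-1-one | COc1cc(C(=O)[C@@H](C)Oc2c(Br)cc(CO[Si](C)(C)C(C)(C)C)cc2OC)cc(OC)c1OC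
F6 | step 7 | (1R,2R)-2-[2-bromo-4-({[tert-butyl(dimethyl)silyl]oxy}methyl)-6-methoxyphenoxy]-1-(3,4,5-trimethoxyphenyl)propan-1-ol | COc1cc([C@@H](O)[C@@H](C)Oc2c(Br)cc(CO[Si](C)(C)C(C)(C)C)cc2OC)cc(OC)c1OC
F0 | step 6 | none | none
F7 | step 5 | (2R)-2-[4-({[tert-butyl(dimethyl)silyl]oxy}methyl)-2,6-dimethoxyphenoxy]propanal | O=C[C@@H](C)Oc1c(OC)cc(CO[Si](C)(C)C(C)(C)C)cc1OC
F8 | step 1 | ethyl (2S)-2-{[(trifluoromethyl)sulfonyl]oxy}propanoate | CCOC(=O)[C@H](C)OS(=O)(=O)C(F)(F)F
A1 | alternative 1 | methyl (2R,3R)-3-methyl-5-oxo-2-(3,4,5-trimethoxyphenyl)-2,3,5,6,7,8-hexahydro-1,4-benzodioxine-7-carboxylate (either C7 epimer) | COc1cc([C@H]2OC3=C(O[C@@H]2C)C(=O)CC(C(=O)OC)C3)cc(OC)c1OC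
A2 | alternative 1 | methyl 4-diazo-3,5-dioxocyclohexane-1-carboxylate | COC(=O)C1CC(=O)C(=[N+]=[N-])C(=O)C1
A3 | alternative 1 | (1R,2R)-1-{[tert-butyl(dimethyl)silyl]oxy}-1-(3,4,5-trimethoxyphenyl)propan-2-ol | COc1cc([C@@H](O[Si](C)(C)C(C)(C)C)[C@@H](C)O)cc(OC)c1OC
A4 | alternative 1 | (1R,2R)-1-(3,4,5-trimethoxyphenyl)propane-1,2-diol | COc1cc([C@@H](O)[C@@H](C)O)cc(OC)c1OC
A5 | alternative 2 | (2R,3R)-3-methyl-2-(3,4,5-trimethoxyphenyl)-2,3-dihydro-1,4-benzodioxine-5,7-diol | COc1cc([C@H]2Oc3cc(O)cc(O)c3O[C@@H]2C)cc(OC)c1OC
A6 | alternative 2 | methyl (5R,6R)-6-methyl-3-(2-oxopropyl)-5-(3,4,5-trimethoxyphenyl)-5,6-dihydro-1,4-dioxine-2-carboxylate | COC(=O)C1=C(CC(C)=O)O[C@H](c2cc(OC)c(OC)c(OC)c2)[C@@H](C)O1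
A7 | alternative 3 | (2R,3R)-5-methoxy-3-methyl-2-(3,4,5-trimethoxyphenyl)-2,3-dihydro-1,4-benzodioxine-7-carbaldehyde (same compound as 13) | COc1cc([C@H]2Oc3cc(C=O)cc(OC)c3O[C@@H]2C)cc(OC)c1OC
A8 | alternative 3 | 3-hydroxy-5-methoxy-4-{[(2R)-1-(3,4,5-trimethoxyphenyl)propan-2-yl]oxy}benzaldehyde | COc1cc(C[C@@H](C)Oc2c(O)cc(C=O)cc2OC)cc(OC)c1OC
A9 | alternative 3 | 3,4-dihydroxy-5-methoxybenzaldehyde | COc1cc(C=O)cc(O)c1O
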